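**Strategy.** The route rests on cutting the C1=C10 alkene of ring A (C1–C5, C10), the ring-fusion double bond next to quaternary C9. (R)-Pulegone supplies ring B (C5–C10), the C8 methyl stereocentre and C4 with both geminal methyls; its ketone carbon is C10. Cuprate addition hangs C1–C3 on C4, two enolate alkylations build quaternary C9, and ozonolysis gives a 1,6-keto aldehyde. Intramolecular McMurry coupling of this keto aldehyde closes ring A and places the trisubstituted alkene regiospecifically at C1=C10 in one operation. The side-chain stereocentre comes from methyl hydrogen (R)-3-methylglutarate, the glyceride from (S)-glycidol.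

Key step: step 7

Remark (numbering and assumption): halimane numbering is used. Ring A = C1–C5 and C10 (C4 carries the geminal methyls), ring B = C5–C10 (C8 carries a methyl, C9 a methyl and the side chain C11–C15, C13 carries a methyl, C15 is the carboxyl carbon). Methyl hydrogen (R)-3-methylglutarate, (S)-glycidol and but-3-en-1-ylmagnesium bromide solution are taken as commercial.

**Step 1**
Reactants: 1 (R)-(+)-pulegone; 2 but-3-en-1-ylmagnesium bromide
Product: 4 (2S,5R)-5-methyl-2-(2-methylhex-5-en-2-yl)cyclohexan-1-one, via bromomagnesium enolate 3 (not isolated)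
Conditions: CuBr·SMe2 (10 mol %), THF/Et2O, −20 °C; aq NH4Cl; then KOH, EtOH/H2O, reflux
Reagents that add atoms: none
Why: Copper-catalysed 1,4-addition of the Grignard reagent to the s-cis β,β-disubstituted enone builds quaternary C4 with C1–C3 attached, and base equilibration of the α-centre C5 should favour the trans isomer with both ring substituents equatorial, C8 being carried over from pulegone.

**Step 2**
Reactants: 4 (2S,5R)-5-methyl-2-(2-methylhex-5-en-2-yl)cyclohexan-1-one
Product: 6 (2S,3R,6S)-2,3-dimethyl-6-(2-methylhex-5-en-2-yl)cyclohexan-1-one, via lithium enolate 5 (not isolated)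
Conditions: LDA, THF, −78 °C; MeI, −78 → 0 °C; then NaOMe (cat.), MeOH, rt
Reagents that add atoms: iodomethane, CI
Why: Kinetic deprotonation takes the unhindered C9 methylene rather than the C5 methine beside the tert-alkyl group, the enolate is C-methylated (enolate alkylation), and methoxide equilibration should give the all-equatorial isomer whose axial C9–H is set up for the next enolisation, the C9 configuration being provisional.

**Step 3**
Reactants: 7 methyl hydrogen (R)-3-methylglutarate
Product: 8 methyl (3R)-5-hydroxy-3-methylpentanoate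
Conditions: BH3·SMe2, THF, −10 → 20 °C; MeOH quench; crude used at once
Reagents that add atoms: none
Why: Borane reduces the free carboxylic acid much faster than the methyl ester, so the two ends of the prochiral glutarate stay differentiated and the C13 stereocentre is carried over untouched.

**Step 4**
Reactants: 8 methyl (3R)-5-hydroxy-3-methylpentanoate
Product: 9 methyl (3S)-5-iodo-3-methylpentanoate
Conditions: I2, PPh3, imidazole, CH2Cl2, 0 °C → rt
Reagents that add atoms: iodine, II
Why: Appel-type iodination of the primary alcohol by SN2 displacement of the oxyphosphonium leaves the remote stereocentre alone, the descriptor changing to S only because iodine alters the CIP priorities.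

**Step 5**
Reactants: 6 (2S,3R,6S)-2,3-dimethyl-6-(2-methylhex-5-en-2-yl)cyclohexan-1-one; 9 methyl (3S)-5-iodo-3-methylpentanoate
Product: 11 methyl (3R)-5-[(1R,3S,6R)-1,6-dimethyl-3-(2-methylhex-5-en-2-yl)-2-oxocyclohexyl]-3-methylpentanoate, via lithium enolate 10 (not isolated)
Conditions: LDA, THF, −78 → 0 °C; then 9, DMPU, −40 °C → rt
Reagents that add atoms: none
Why: LDA removes the axial C9–H (the C5–H beside the tert-alkyl group is shielded and would give a badly strained enolate) and the tetrasubstituted enolate is C-alkylated by the primary iodide (enolate alkylation creating quaternary C9), the electrophile being expected to enter axially on the face anti to the pseudo-equatorial C5 tert-alkyl group, which places the side chain cis to the C8 methyl and the C9 methyl trans to it.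

**Step 6**
Reactants: 11 methyl (3R)-5-[(1R,3S,6R)-1,6-dimethyl-3-(2-methylhex-5-en-2-yl)-2-oxocyclohexyl]-3-methylpentanoate
Product: 13 methyl (3R)-5-[(1R,3S,6R)-1,6-dimethyl-3-(2-methyl-5-oxopentan-2-yl)-2-oxocyclohexyl]-3-methylpentanoate, via ozonide 12 (not isolated)
Conditions: O3, CH2Cl2, −78 °C; then PPh3, −78 °C → rt
Reagents that add atoms: ozone, [O-][O+]=O
Why: Ozonolysis of the only C=C bond with reductive work-up cleaves the terminal alkene to the C1 aldehyde under neutral conditions that leave the ester, the ketone and the epimerisable C5 untouched.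

**Step 7**
Reactants: 13 methyl (3R)-5-[(1R,3S,6R)-1,6-dimethyl-3-(2-methyl-5-oxopentan-2-yl)-2-oxocyclohexyl]-3-methylpentanoate
Product: 14 methyl (3R)-3-methyl-5-[(1R,2R,4aS)-1,2,5,5-tetramethyl-1,2,3,4,4a,5,6,7-octahydronaphthalen-1-yl]pentanoate
Conditions: TiCl3(DME)1.5, Zn–Cu couple, DME, reflux; slow addition of 13 (syringe pump, high dilution)
Reagents that add atoms: none
Why: Low-valent titanium transfers single electrons to the aldehyde C1 and the ketone C10, the two ketyls couple to a titanium-bound 1,2-diolate (C1–C10 bond formed), and at reflux both C–O bonds are cleaved on the titanium surface to leave the C1=C10 alkene. The closest known reaction type is the intramolecular McMurry keto-aldehyde coupling to cycloalkenes. Ring A (C1–C5, C10) is closed as a six-membered ring by reductive carbonyl–carbonyl coupling of the 1,6-dicarbonyl unit (formally a 6-exo ketyl addition to the ring B ketone), fused to ring B at C5–C10. No stereocentre is created; C5, C8, C9 and C13 are spectators, and C5, although α to the ketone, should not enolise under these non-basic conditions. The step needs intramolecular over intermolecular coupling (slow addition at high dilution and the favourable six-membered ring), chemoselectivity over the methyl ester (esters couple far more slowly than aldehydes and ketones) and tolerance of the congested C10 carbonyl between C9 and C5, for which the oxophilic, sterically undemanding titanium surface is the best precedent. Because the alkene can only form between the two former carbonyl carbons, its position is fixed at C1=C10 with no isomer towards C5.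

**Step 8**
Reactants: 14 methyl (3R)-3-methyl-5-[(1R,2R,4aS)-1,2,5,5-tetramethyl-1,2,3,4,4a,5,6,7-octahydronaphthalen-1-yl]pentanoate
Product: 16 (3R)-3-methyl-5-[(1R,2R,4aS)-1,2,5,5-tetramethyl-1,2,3,4,4a,5,6,7-octahydronaphthalen-1-yl]pentanoic acid, via lithium carboxylate 15 (not isolated)
Conditions: LiOH·H2O, THF/MeOH/H2O, rt; then cold 1 M HCl to pH 3
Reagents that add atoms: lithium hydroxide, [Li+].[OH-]
Why: Saponification of the unhindered methyl ester with no epimerisable centre α to the carboxyl (C13 is β), followed by a mild acidification that should not isomerise the trisubstituted alkene.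

**Step 9**
Reactants: 17 (S)-glycidol
Product: 18 [(2R)-oxiran-2-yl]methyl acetate
Conditions: Ac2O, Et3N, DMAP (cat.), CH2Cl2, 0 °C
Reagents that add atoms: acetic anhydride, CC(=O)OC(C)=O
Why: DMAP-catalysed O-acylation of the primary alcohol leaves the epoxide and its stereocentre untouched, the descriptor changing from S to R only through the CIP priorities.

**Step 10**
Reactants: 16 (3R)-3-methyl-5-[(1R,2R,4aS)-1,2,5,5-tetramethyl-1,2,3,4,4a,5,6,7-octahydronaphthalen-1-yl]pentanoic acid; 18 [(2R)-oxiran-2-yl]methyl acetate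
Product: 19 (2S)-3-(acetyloxy)-2-hydroxypropyl (3R)-3-methyl-5-[(1R,2R,4aS)-1,2,5,5-tetramethyl-1,2,3,4,4a,5,6,7-octahydronaphthalen-1-yl]pentanoate (target)
Conditions: (salen)Co(OAc) (2 mol %; trivalent cobalt; salen = N,N′-bis(3,5-di-tert-butylsalicylidene)-1,2-cyclohexanediamine dianion, racemic), iPr2NEt (cat.), tert-butyl methyl ether, rt
Reagents that add atoms: none
Why: Lewis-acid-catalysed ring opening of the terminal epoxide by the carboxylic acid at the unsubstituted CH2 (the glycidyl ester route to 1,3-diacylglycerols) gives the 1-acyl-3-acetyl glycerol directly, and since no bond at the stereocentre is broken the (S)-configured secondary alcohol follows from (S)-glycidol while the near-neutral conditions should suppress acyl migration.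

**Compound list**
1 | (R)-(+)-pulegone, (5R)-5-methyl-2-(propan-2-ylidene)cyclohexan-1-one | C[C@@H]1CCC(=C(C)C)C(=O)C1 | starting material
2 | but-3-en-1-ylmagnesium bromide | C=CCC[Mg]Br | starting material
3 | bromomagnesium (5R)-5-methyl-2-(2-methylhex-5-en-2-yl)cyclohex-1-en-1-olate | C[C@@H]1CCC(C(C)(C)CCC=C)=C(O[Mg]Br)C1 | intermediate (not isolated)
4 | (2S,5R)-5-methyl-2-(2-methylhex-5-en-2-yl)cyclohexan-1-one | C[C@@H]1CC[C@@H](C(C)(C)CCC=C)C(=O)C1 | intermediate
5 | lithium (3R,6S)-3-methyl-6-(2-methylhex-5-en-2-yl)cyclohex-1-en-1-olate | C[C@@H]1CC[C@@H](C(C)(C)CCC=C)C(O[Li])=C1 | intermediate (not isolated)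
6 | (2S,3R,6S)-2,3-dimethyl-6-(2-methylhex-5-en-2-yl)cyclohexan-1-one | C[C@@H]1CC[C@@H](C(C)(C)CCC=C)C(=O)[C@H]1C | intermediate
7 | methyl hydrogen (R)-3-methylglutarate, (3R)-5-methoxy-3-methyl-5-oxopentanoic acid | COC(=O)C[C@H](C)CC(=O)O | starting material
8 | methyl (3R)-5-hydroxy-3-methylpentanoate | COC(=O)C[C@H](C)CCO | intermediate
9 | methyl (3S)-5-iodo-3-methylpentanoate | COC(=O)C[C@H](C)CCI | intermediate
10 | lithium (3R,6S)-2,3-dimethyl-6-(2-methylhex-5-en-2-yl)cyclohex-1-en-1-olate | C[C@@H]1CC[C@@H](C(C)(C)CCC=C)C(O[Li])=C1C | intermediate (not isolated)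
11 | methyl (3R)-5-[(1R,3S,6R)-1,6-dimethyl-3-(2-methylhex-5-en-2-yl)-2-oxocyclohexyl]-3-methylpentanoate | COC(=O)C[C@H](C)CC[C@@]1(C)C(=O)[C@H](C(C)(C)CCC=C)CC[C@H]1C | intermediate
12 | 1,2,4-trioxolane (ozonide) of 11, both epimers at the trioxolane carbon | COC(=O)C[C@H](C)CC[C@@]1(C)C(=O)[C@H](C(C)(C)CCC2OCOO2)CC[C@H]1C | intermediate (not isolated)
13 | methyl (3R)-5-[(1R,3S,6R)-1,6-dimethyl-3-(2-methyl-5-oxopentan-2-yl)-2-oxocyclohexyl]-3-methylpentanoate | COC(=O)C[C@H](C)CC[C@@]1(C)C(=O)[C@H](C(C)(C)CCC=O)CC[C@H]1C | intermediate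
14 | methyl (3R)-3-methyl-5-[(1R,2R,4aS)-1,2,5,5-tetramethyl-1,2,3,4,4a,5,6,7-octahydronaphthalen-1-yl]pentanoate | COC(=O)C[C@H](C)CC[C@@]1(C)C2=CCCC(C)(C)[C@@H]2CC[C@H]1C | intermediate
15 | lithium (3R)-3-methyl-5-[(1R,2R,4aS)-1,2,5,5-tetramethyl-1,2,3,4,4a,5,6,7-octahydronaphthalen-1-yl]pentanoate | [Li+].[O-]C(=O)C[C@H](C)CC[C@@]1(C)C2=CCCC(C)(C)[C@@H]2CC[C@H]1C | intermediate (not isolated)
16 | (3R)-3-methyl-5-[(1R,2R,4aS)-1,2,5,5-tetramethyl-1,2,3,4,4a,5,6,7-octahydronaphthalen-1-yl]pentanoic acid | OC(=O)C[C@H](C)CC[C@@]1(C)C2=CCCC(C)(C)[C@@H]2CC[C@H]1C | intermediate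
17 | (S)-glycidol, [(2S)-oxiran-2-yl]methanol | OC[C@H]1CO1 | starting material
18 | [(2R)-oxiran-2-yl]methyl acetate | CC(=O)OC[C@H]1CO1 | intermediate
19 | (2S)-3-(acetyloxy)-2-hydroxypropyl (3R)-3-methyl-5-[(1R,2R,4aS)-1,2,5,5-tetramethyl-1,2,3,4,4a,5,6,7-octahydronaphthalen-1-yl]pentanoate | CC(=O)OC[C@H](O)COC(=O)C[C@H](C)CC[C@@]1(C)C2=CCCC(C)(C)[C@@H]2CC[C@H]1C | target

**Totals.** Total step count: 10. Longest linear sequence: 7 steps (steps 1, 2, 5, 6, 7, 8, 10 from pulegone).

**Steps most likely to fail**

Step 7 (key step). The reductive coupling may stall before or at the diolate stage, or lose out to simple reduction of the aldehyde or to intermolecular coupling, because the C10 carbonyl sits between quaternary C9 and the tert-alkyl-bearing C5; slow attack on the ester is a further drain. Fallback, setting out from 11 and coming back at 14: the carbonyl coupling is replaced by olefin metathesis. Ketone 11 is methylenated at C10 under non-basic conditions that spare the ester and C5 (Zn, CH2Br2, TiCl4, THF/CH2Cl2, 0 °C → rt) to give methyl (3R)-5-[(1R,3S,6R)-1,6-dimethyl-2-methylidene-3-(2-methylhex-5-en-2-yl)cyclohexyl]-3-methylpentanoate F1. Ring-closing metathesis of F1 (second-generation Hoveyda–Grubbs catalyst, toluene, 80 °C) then forms the same C1=C10 bond with loss of ethylene and delivers 14.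

Step 5. Facial selectivity may be poor (competing attack anti to the C8 methyl instead of anti to the C5 substituent), and C-alkylation of the hindered tetrasubstituted enolate by an unactivated primary iodide may be sluggish. Fallback, setting out from 6 and coming back at 11: the chain is introduced by a Michael reaction, which has a later transition state and a stronger axial preference, and C13 is set afterwards by catalyst control. Ketone 6 is converted (LDA, THF; then TMSCl) into trimethyl{[(3R,6S)-2,3-dimethyl-6-(2-methylhex-5-en-2-yl)cyclohex-1-en-1-yl]oxy}silane F2. Mukaiyama–Michael addition of F2 to methyl vinyl ketone (TiCl4, CH2Cl2, −78 °C) gives (2R,3R,6S)-2,3-dimethyl-6-(2-methylhex-5-en-2-yl)-2-(3-oxobutyl)cyclohexan-1-one F3. Horner–Wadsworth–Emmons olefination of the unhindered methyl ketone (trimethyl phosphonoacetate, NaH, THF) gives, after removal of the Z isomer, methyl (2E)-5-[(1R,3S,6R)-1,6-dimethyl-3-(2-methylhex-5-en-2-yl)-2-oxocyclohexyl]-3-methylpent-2-enoate F4. Copper hydride asymmetric conjugate reduction of F4 (Cu(OAc)2 cat., the enantiomer of p-tol-BINAP that gives the 3R ester, polymethylhydrosiloxane, tBuOH, toluene) returns to 11.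

Step 10. Regiocontrol of the epoxide opening may be incomplete (attack at the internal carbon), and acyl migration between the glycerol oxygens would scramble the 1,3-diester and erode the configuration at the carbinol carbon. Fallback, setting out from 16 and coming back at 19: the glycerol unit is built stepwise on a protected chiral glycerol. Acid 16 is esterified with (R)-solketal (OC[C@@H]1COC(C)(C)O1; DCC, DMAP cat., CH2Cl2) to give [(4S)-2,2-dimethyl-1,3-dioxolan-4-yl]methyl (3R)-3-methyl-5-[(1R,2R,4aS)-1,2,5,5-tetramethyl-1,2,3,4,4a,5,6,7-octahydronaphthalen-1-yl]pentanoate F5. The acetonide is removed (80% aq AcOH, rt) to give (2S)-2,3-dihydroxypropyl (3R)-3-methyl-5-[(1R,2R,4aS)-1,2,5,5-tetramethyl-1,2,3,4,4a,5,6,7-octahydronaphthalen-1-yl]pentanoate F6. Selective acetylation of the primary hydroxyl of F6 (AcCl, 2,4,6-collidine, CH2Cl2, −78 °C) gives 19.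

**Further compounds**
F1 | step 7 | methyl (3R)-5-[(1R,3S,6R)-1,6-dimethyl-2-methylidene-3-(2-methylhex-5-en-2-yl)cyclohexyl]-3-methylpentanoate | COC(=O)C[C@H](C)CC[C@@]1(C)C(=C)[C@H](C(C)(C)CCC=C)CC[C@H]1C
F2 | step 5 | trimethyl{[(3R,6S)-2,3-dimethyl-6-(2-methylhex-5-en-2-yl)cyclohex-1-en-1-yl]oxy}silane | C[C@@H]1CC[C@@H](C(C)(C)CCC=C)C(O[Si](C)(C)C)=C1C
F3 | step 5 | (2R,3R,6S)-2,3-dimethyl-6-(2-methylhex-5-en-2-yl)-2-(3-oxobutyl)cyclohexan-1-one | CC(=O)CC[C@@]1(C)C(=O)[C@H](C(C)(C)CCC=C)CC[C@H]1C
F4 | step 5 | methyl (2E)-5-[(1R,3S,6R)-1,6-dimethyl-3-(2-methylhex-5-en-2-yl)-2-oxocyclohexyl]-3-methylpent-2-enoate | COC(=O)/C=C(\C)CC[C@@]1(C)C(=O)[C@H](C(C)(C)CCC=C)CC[C@H]1C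
F5 | step 10 | [(4S)-2,2-dimethyl-1,3-dioxolan-4-yl]methyl (3R)-3-methyl-5-[(1R,2R,4aS)-1,2,5,5-tetramethyl-1,2,3,4,4a,5,6,7-octahydronaphthalen-1-yl]pentanoate | CC1(C)OC[C@@H](COC(=O)C[C@H](C)CC[C@@]2(C)C3=CCCC(C)(C)[C@@H]3CC[C@H]2C)O1
F6 | step 10 | (2S)-2,3-dihydroxypropyl (3R)-3-methyl-5-[(1R,2R,4aS)-1,2,5,5-tetramethyl-1,2,3,4,4a,5,6,7-octahydronaphthalen-1-yl]pentanoate | OC[C@H](O)COC(=O)C[C@H](C)CC[C@@]1(C)C2=CCCC(C)(C)[C@@H]2CC[C@H]1C
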